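## Retrosynthetic overview

1. Target 11 ⇒ ketol 8 + angelic acid 9 (ester C–O bond, last step).
2. Ketol 8 ⇒ (S)-epoxy ketone 7 by one cation–olefin cascade started at the chelated epoxy ketone. Ring A closes first (C4–C5), ring B second (C10–C9), then H7 is lost. This is the new step.
3. Epoxy ketone 7 ⇒ achiral dienone 6 by amine-salt-catalysed asymmetric epoxidation with H2O2, which sets the only externally controlled stereocentre.
4. Dienone 6 ⇒ enynol 5 (Meyer–Schuster) ⇒ allylic bromide 3 + 2-methylbut-3-yn-2-ol 4 (copper-catalysed coupling).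
5. Bromide 3 ⇒ auraptene 1 by SeO2 allylic oxidation and Appel bromination.

## Assumptions

- Auraptene (1) is bought as a catalogue compound; it is otherwise one step from umbelliferone and geranyl bromide.
- The sense of induction in step 5 is assumed. If the quinine-derived amine gives the (R)-epoxide, its quinidine-derived pseudoenantiomer is used instead.
- Numbering: open-chain compounds are numbered along the chain from the ether carbon (C1). Bicyclic compounds use drimane numbering (C2 ketone, C3 oxygenated carbon, C4 gem-dimethyl, C5/C10 ring fusion, C7=C8 alkene, C9 bearing C11H2–OAr).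
- Target stereochemistry as read from the SMILES: 3S, 5S, 9R, 10R. The ring fusion is trans, and the 3-ester oxygen, the C10 methyl and the C9 CH2OAr group are all on the same face.

## Route

Step 1
Reactants: 1 auraptene (7-geranyloxycoumarin)
Product: 2 (2E,6E)-8-hydroxyauraptene
Conditions: SeO2 (0.3 equiv), t-BuOOH (2.5 equiv), salicylic acid (0.1 equiv), CH2Cl2, rt
Reagents that add atoms: tert-butyl hydroperoxide, CC(C)(C)OO (terminal oxidant; its oxygen is relayed by catalytic SeO2, O=[Se]=O)
Why: Riley allylic oxidation (ene reaction, then [2,3]-sigmatropic shift) picks the E-methyl group of the electron-rich terminal trisubstituted alkene, the 2,3-alkene being deactivated by the allylic aryloxy group; no stereocentre is formed.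

Step 2
Reactants: 2 (2E,6E)-8-hydroxyauraptene
Product: 3 (2E,6E)-8-bromoauraptene
Conditions: CBr4, PPh3, CH2Cl2, 0 °C
Reagents that add atoms: carbon tetrabromide, BrC(Br)(Br)Br
Why: Appel reaction; bromide displaces the oxyphosphonium of the primary allylic alcohol in SN2 fashion at 0 °C, without allylic transposition or loss of the 6E geometry.

Step 3
Reactants: 3 (2E,6E)-8-bromoauraptene; 4 2-methylbut-3-yn-2-ol
Product: 5 enynol 7-{[(2E,6E)-11-hydroxy-3,7,11-trimethyldodeca-2,6-dien-9-yn-1-yl]oxy}-2H-chromen-2-one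
Conditions: CuI (10 mol %), K2CO3 (1.5 equiv), n-Bu4NCl (10 mol %), DMF, rt
Reagents that add atoms: none
Why: Copper-catalysed allyl–alkynyl coupling; the alkynylcopper species (RC≡CCu) formed from 4 attacks the unhindered primary carbon of the allylic bromide (SN2, not SN2′), the tertiary hydroxyl is not alkylated by K2CO3, and all compounds stay achiral.

Step 4
Reactants: 5 enynol
Product: 6 dienone 7-{[(2E,6E)-3,7,11-trimethyl-9-oxododeca-2,6,10-trien-1-yl]oxy}-2H-chromen-2-one
Conditions: Ph3PAuNTf2 (2 mol %), MeOH (1 equiv), toluene, rt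
Reagents that add atoms: none
Why: Meyer–Schuster rearrangement; the activated alkyne undergoes a formal 1,3-hydroxyl shift to an allenol that tautomerises to the β,β-dimethyl enone, under neutral conditions that keep the 6,7-alkene out of conjugation.

Step 5
Reactants: 6 dienone
Product: 7 (S)-epoxy ketone 7-{[(2E,6E)-9-[(2S)-3,3-dimethyloxiran-2-yl]-3,7-dimethyl-9-oxonona-2,6-dien-1-yl]oxy}-2H-chromen-2-one
Conditions: 9-amino-9-deoxy-epi-quinine (10 mol %), CF3CO2H (20 mol %), 50 % aq. H2O2 (1.5 equiv), 1,4-dioxane, 30 °C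
Reagents that add atoms: hydrogen peroxide, OO
Why: Iminium-catalysed nucleophilic (Weitz–Scheffer-type) epoxidation; only the enone condenses with the primary amine, H2O2 adds to C11 of the iminium ion and the enamine then closes on the peroxide oxygen at C10 on the face set by the protonated quinuclidine, giving the (S) centre (the first stereocentre of the route) while the electron-rich alkenes and the coumarin do not react.

Step 6
Reactants: 7 (S)-epoxy ketone
Product: 8 ketol 7-{[(1R,4aS,6S,8aR)-6-hydroxy-2,5,5,8a-tetramethyl-7-oxo-1,4,4a,5,6,7,8,8a-octahydronaphthalen-1-yl]methoxy}-2H-chromen-2-one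
Conditions: SnCl4 (2.2 equiv), CH2Cl2, −78 to −40 °C; aq. NaHCO3
Reagents that add atoms: none
Why: Proposed new method: an α,β-epoxy ketone used as the initiator of a cation–olefin bicyclisation; SnCl4 binds the ketone and epoxide oxygens in a five-membered chelate, which holds C=O and the C3–O bond syn-coplanar (the geometry of an equatorial α-oxygen on a cyclohexanone), weakens only the distal tertiary C–O bond, and lowers the migratory aptitude of the acyl group that would otherwise shift to the β-cation; the 6,7-alkene opens the epoxide from the back in a chair–chair array, the 2,3-alkene closes ring B and H7 is lost, so the two E-alkenes give the trans ring fusion with equatorial CH2OAr and equatorial 3-OH, and C5, C9 and C10 are all relayed from the epoxide carbon, which keeps its configuration; the closest known reaction type is the Lewis-acid epoxide-initiated polyene cyclisation of epoxy-farnesyl derivatives, and the competing known reactivity is the Lewis-acid 1,2-acyl shift of α,β-epoxy ketones.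

Step 7
Reactants: 8 ketol; 9 angelic acid
Product: 11 (3S)-3-angeloyloxy-2-oxodrim-7-en-11-yl umbelliferyl ether (the target), via angelic 2,4,6-trichlorobenzoic anhydride 10 (not isolated)
Conditions: 9, 2,4,6-Cl3C6H2COCl, Et3N, toluene, rt; then 8, 80 °C
Reagents that add atoms: 2,4,6-trichlorobenzoyl chloride, O=C(Cl)c1c(Cl)cc(Cl)cc1Cl (its aroyl group is in 10 only and is lost again on the way to 11)
Why: Yamaguchi-type esterification through the mixed anhydride without a nucleophilic catalyst, the usual way to acylate a hindered secondary alcohol with angelic acid without Z-to-E isomerisation to the tiglate; C3 and the other three stereocentres are not touched.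

## Compound list

1 | auraptene, 7-{[(2E)-3,7-dimethylocta-2,6-dien-1-yl]oxy}-2H-chromen-2-one | CC(C)=CCC/C(C)=C/COc1ccc2ccc(=O)oc2c1 | starting material
2 | 7-{[(2E,6E)-8-hydroxy-3,7-dimethylocta-2,6-dien-1-yl]oxy}-2H-chromen-2-one | OC/C(C)=C/CC/C(C)=C/COc1ccc2ccc(=O)oc2c1 | intermediate
3 | 7-{[(2E,6E)-8-bromo-3,7-dimethylocta-2,6-dien-1-yl]oxy}-2H-chromen-2-one | BrC/C(C)=C/CC/C(C)=C/COc1ccc2ccc(=O)oc2c1 | intermediate
4 | 2-methylbut-3-yn-2-ol | CC(C)(O)C#C | starting material
5 | 7-{[(2E,6E)-11-hydroxy-3,7,11-trimethyldodeca-2,6-dien-9-yn-1-yl]oxy}-2H-chromen-2-one | CC(C)(O)C#CC/C(C)=C/CC/C(C)=C/COc1ccc2ccc(=O)oc2c1 | intermediate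
6 | 7-{[(2E,6E)-3,7,11-trimethyl-9-oxododeca-2,6,10-trien-1-yl]oxy}-2H-chromen-2-one | CC(C)=CC(=O)C/C(C)=C/CC/C(C)=C/COc1ccc2ccc(=O)oc2c1 | intermediate
7 | 7-{[(2E,6E)-9-[(2S)-3,3-dimethyloxiran-2-yl]-3,7-dimethyl-9-oxonona-2,6-dien-1-yl]oxy}-2H-chromen-2-one | CC1(C)O[C@@H]1C(=O)C/C(C)=C/CC/C(C)=C/COc2ccc3ccc(=O)oc3c2 | intermediate
8 | 7-{[(1R,4aS,6S,8aR)-6-hydroxy-2,5,5,8a-tetramethyl-7-oxo-1,4,4a,5,6,7,8,8a-octahydronaphthalen-1-yl]methoxy}-2H-chromen-2-one | O[C@@H]1C(=O)C[C@@]2(C)[C@H](COc3ccc4ccc(=O)oc4c3)C(C)=CC[C@@H]2C1(C)C | intermediate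
9 | angelic acid, (2Z)-2-methylbut-2-enoic acid | C/C=C(/C)C(=O)O | starting material
10 | angelic 2,4,6-trichlorobenzoic anhydride | C/C=C(/C)C(=O)OC(=O)c1c(Cl)cc(Cl)cc1Cl | intermediate (not isolated)
11 | (2S,4aR,5R,8aS)-1,1,4a,6-tetramethyl-3-oxo-5-{[(2-oxo-2H-chromen-7-yl)oxy]methyl}-1,2,3,4,4a,5,8,8a-octahydronaphthalen-2-yl (2Z)-2-methylbut-2-enoate | C/C=C(/C)C(=O)O[C@@H]1C(=O)C[C@@]2(C)[C@H](COc3ccc4ccc(=O)oc4c3)C(C)=CC[C@@H]2C1(C)C | target

## Step count and risk

Total step count: 7. Longest linear sequence: 7 (1 → 11).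

Steps most likely to fail:

**Step 5 (asymmetric epoxidation).** Two risks. The α′-CH2 of 6 is both allylic and α to the ketone, so the amine catalyst may move the 6,7-alkene into conjugation through a dienamine. The ee for an acyclic β,β-dimethyl enone is also uncertain, because the stereocentre is set in the ring-closing step and not in the peroxide addition.

Fallback, setting out from dienone 6 and coming back at epoxy ketone 7: the stereocentre is set by reagent-controlled reduction and relayed by a hydroxyl-directed epoxidation. Corey–Bakshi–Shibata reduction of 6 with (R)-1-methyl-3,3-diphenyl-tetrahydropyrrolo[1,2-c][1,3,2]oxazaborole (10 mol %) and catecholborane in toluene at −78 °C treats the alkenyl group as the large substituent. It gives the (9S)-dienol 7-{[(2E,6E,9S)-9-hydroxy-3,7,11-trimethyldodeca-2,6,10-trien-1-yl]oxy}-2H-chromen-2-one F1, still by metal-free asymmetric catalysis. Ti(OiPr)4/t-BuOOH in CH2Cl2 at −20 °C then epoxidises only the allylic-alcohol alkene. A(1,3) strain from the cis-methyl group directs oxygen to the hydroxyl face, giving the threo (9S,10R) epoxy alcohol F2. The minor erythro isomer is removed here by chromatography, so the ee is not eroded. Dess–Martin periodinane with NaHCO3 in CH2Cl2 returns 7; the epoxide carbon is now named (S) only because the ranking of its neighbours changes.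

**Step 6 (new epoxy-ketone bicyclisation).** Possible failures:
- 1,2-acyl shift of the opened epoxide to a β-keto aldehyde;
- loss of the acidic H1 from the monocyclic cation to give a conjugated enone before ring B closes;
- exocyclic alkene isomers instead of the 7,8-alkene;
- ionisation of the allylic coumarinyl ether by the Lewis acid.

Fallback with known chemistry, setting out from dienone 6 and coming back at target 11: the ketone is carried as a silyl-protected carbinol through a conventional epoxide-initiated polyene cyclisation. Dienone 6 is taken through the dienol F1 and the threo epoxy alcohol F2 exactly as in the step 5 fallback. TBSCl and imidazole in DMF give the silyl ether 7-{[(2E,6E,9S)-9-(tert-butyldimethylsilyloxy)-9-[(2R)-3,3-dimethyloxiran-2-yl]-3,7-dimethylnona-2,6-dien-1-yl]oxy}-2H-chromen-2-one F3. MeAlCl2 in CH2Cl2 at −78 °C cyclises this plain trisubstituted epoxide, which has no acyl group to migrate and no acidic H1. The threo configuration places the silyloxy group equatorial in the chair transition state, giving 7-{[(1R,4aS,6S,7S,8aR)-7-(tert-butyldimethylsilyloxy)-6-hydroxy-2,5,5,8a-tetramethyl-1,4,4a,5,6,7,8,8a-octahydronaphthalen-1-yl]methoxy}-2H-chromen-2-one F4. The 3-hydroxyl is esterified with angelic acid 9 through anhydride 10 as in step 7 to give the 3-angelate 2-silyl ether F5. HF·pyridine in THF at 0 °C (acidic, so no 3-to-2 acyl migration) frees the 2-hydroxy 3-angelate F6. Dess–Martin periodinane with NaHCO3 in CH2Cl2 then gives 11.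

**Step 7 (angeloylation).** The hydroxyl is neopentyl-like and next to a ketone, so acylation may be slow, and forcing conditions invite angelate-to-tiglate isomerisation or enolisation at C3.

Fallback, setting out from ketol 8 and coming back at target 11: the Z-alkene is built on the ester after acylation with a small acid that cannot isomerise. But-2-ynoic acid, DCC and catalytic DMAP in CH2Cl2 at −20 °C give the but-2-ynoate of 8, F7. At this stage the aryl ether is homoallylic, no longer allylic, so zerovalent palladium is tolerated. Syn hydrostannation with Bu3SnH and Pd(PPh3)4 in THF at 0 °C places tin α to the ester and gives the (E)-2-(tributylstannyl)but-2-enoate of 8, F8. Stille methylation with MeI, Pd2(dba)3, P(o-tolyl)3, CuCl and K2CO3 in DMF at 60 °C replaces tin by methyl with retention, which is the angelate 11.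

## Further compounds

F1 | step 5 | 7-{[(2E,6E,9S)-9-hydroxy-3,7,11-trimethyldodeca-2,6,10-trien-1-yl]oxy}-2H-chromen-2-one | CC(C)=C[C@@H](O)C/C(C)=C/CC/C(C)=C/COc1ccc2ccc(=O)oc2c1
F2 | step 5 | 7-{[(2E,6E,9S)-9-[(2R)-3,3-dimethyloxiran-2-yl]-9-hydroxy-3,7-dimethylnona-2,6-dien-1-yl]oxy}-2H-chromen-2-one | CC1(C)O[C@@H]1[C@@H](O)C/C(C)=C/CC/C(C)=C/COc2ccc3ccc(=O)oc3c2
F3 | step 6 | 7-{[(2E,6E,9S)-9-(tert-butyldimethylsilyloxy)-9-[(2R)-3,3-dimethyloxiran-2-yl]-3,7-dimethylnona-2,6-dien-1-yl]oxy}-2H-chromen-2-one | CC1(C)O[C@@H]1[C@@H](O[Si](C)(C)C(C)(C)C)C/C(C)=C/CC/C(C)=C/COc2ccc3ccc(=O)oc3c2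
F4 | step 6 | 7-{[(1R,4aS,6S,7S,8aR)-7-(tert-butyldimethylsilyloxy)-6-hydroxy-2,5,5,8a-tetramethyl-1,4,4a,5,6,7,8,8a-octahydronaphthalen-1-yl]methoxy}-2H-chromen-2-one | O[C@@H]1[C@@H](O[Si](C)(C)C(C)(C)C)C[C@@]2(C)[C@H](COc3ccc4ccc(=O)oc4c3)C(C)=CC[C@@H]2C1(C)C
F5 | step 6 | 3-O-angeloyl derivative of F4 (2-silyl ether, 3-angelate) | C/C=C(/C)C(=O)O[C@@H]1[C@@H](O[Si](C)(C)C(C)(C)C)C[C@@]2(C)[C@H](COc3ccc4ccc(=O)oc4c3)C(C)=CC[C@@H]2C1(C)C
F6 | step 6 | 2-hydroxy 3-angelate (F5 without the silyl group; the 2-dihydro form of 11) | C/C=C(/C)C(=O)O[C@@H]1[C@@H](O)C[C@@]2(C)[C@H](COc3ccc4ccc(=O)oc4c3)C(C)=CC[C@@H]2C1(C)C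
F7 | step 7 | but-2-ynoate ester of ketol 8 | CC#CC(=O)O[C@@H]1C(=O)C[C@@]2(C)[C@H](COc3ccc4ccc(=O)oc4c3)C(C)=CC[C@@H]2C1(C)C
F8 | step 7 | (E)-2-(tributylstannyl)but-2-enoate ester of ketol 8 | C/C=C(/[Sn](CCCC)(CCCC)CCCC)C(=O)O[C@@H]1C(=O)C[C@@]2(C)[C@H](COc3ccc4ccc(=O)oc4c3)C(C)=CC[C@@H]2C1(C)C
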